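**Retrosynthetic overview**

- Target ⇒ salicylaldehyde ether of the racemic side chain. The last operation closes the pyranone ring (phenol acylation and intramolecular Wittig with Ph3P=C=C=O) and then, in the same flask, the oxirane ring (Ti(OiPr)4/L-(+)-tartrate/t-BuOOH kinetic-resolution epoxidation, which sets C5 and C6).
- Salicylaldehyde ether ⇒ (E)-3,7-dimethylocta-2,6-diene-1,5-diol + 2,4-dihydroxy-3-methoxybenzaldehyde (Mitsunobu C–O bond at the 4-OH).
- Diol ⇒ 6-methylhept-5-en-1-yn-4-ol (Zr-catalysed methylalumination, then CH2O) ⇒ prenal + propargyl bromide (Barbier).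
- Ring order: benzene ring bought; pyranone ring, then oxirane ring, both in the final operation.

Assumption: 2,4-dihydroxy-3-methoxybenzaldehyde is bought as a catalogue aldehyde.

**Step 1**
Reactants: 1 3-methylbut-2-enal (prenal); 2 3-bromoprop-1-yne (propargyl bromide)
Product: 4 rac-6-methylhept-5-en-1-yn-4-ol, via allenylzinc bromide 3 (not isolated)
Conditions: Zn dust, THF/sat. aq. NH4Cl, 0 °C to rt
Reagents that add atoms: none
Why: Barbier propargylation, in which allenylzinc bromide formed in situ adds 1,2 to the enal through a cyclic SE2′ transition state to give the homopropargylic alcohol; the carbinol centre (later C5) is made racemic on purpose and resolved in step 4.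

**Step 2**
Reactants: 4 rac-6-methylhept-5-en-1-yn-4-ol
Product: 7 rac-(2E)-3,7-dimethylocta-2,6-diene-1,5-diol, via alkenyldimethylalane 5 (not isolated), via lithium alkenylalanate 6 (not isolated)
Conditions: Me3Al (3 equiv), Cp2ZrCl2 (0.25 equiv), CH2Cl2, 0 °C to rt; volatiles off; n-BuLi (1.1 equiv), THF/hexane, −78 to 0 °C; (CH2O)n, rt; aq. potassium sodium tartrate (KNaC4H4O6) work-up
Reagents that add atoms: trimethylaluminium C[Al](C)C; formaldehyde (from paraformaldehyde) C=O
Why: Negishi zirconium-catalysed carboalumination, in which syn addition of Me–Al across the terminal alkyne (methyl to the internal carbon, hydroxyl carried as its aluminium alkoxide) fixes the E trisubstituted alkene and the alanate made with n-BuLi is hydroxymethylated by formaldehyde with retention of geometry; no stereocentre is touched.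

**Step 3**
Reactants: 7 rac-(2E)-3,7-dimethylocta-2,6-diene-1,5-diol; 8 2,4-dihydroxy-3-methoxybenzaldehyde
Product: 9 rac-2-hydroxy-4-{[(2E)-5-hydroxy-3,7-dimethylocta-2,6-dien-1-yl]oxy}-3-methoxybenzaldehyde
Conditions: PPh3 (1.2 equiv), DIAD (1.2 equiv), THF, 0 °C to rt
Reagents that add atoms: none
Why: Mitsunobu etherification, in which the unhindered primary allylic hydroxyl is activated and displaced in an SN2 sense by the more acidic, non-chelated 4-OH of 8 (the 2-OH is hydrogen-bonded to the aldehyde), leaving the secondary carbinol and the E alkene untouched.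

**Step 4**
Reactants: 9 rac-2-hydroxy-4-{[(2E)-5-hydroxy-3,7-dimethylocta-2,6-dien-1-yl]oxy}-3-methoxybenzaldehyde
Product: 12 7-{[(2E,5S)-5-[(2S)-3,3-dimethyloxiran-2-yl]-5-hydroxy-3-methylpent-2-en-1-yl]oxy}-8-methoxy-2H-chromen-2-one, via ester ylide 10 (not isolated), via racemic coumarin allylic alcohol 11 (not isolated)
Conditions: Ph3P=C=C=O (1.0 equiv), PhMe, 70 °C, 3 h; then CH2Cl2, 4 Å MS, Ti(OiPr)4 (0.2 equiv), diisopropyl L-(+)-tartrate (0.24 equiv), t-BuOOH (0.45 equiv, decane), −20 °C, 24–48 h; sat. aq. Na2SO4/Et2O work-up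
Reagents that add atoms: (triphenylphosphoranylidene)ketene O=C=C=P(c1ccccc1)(c1ccccc1)c1ccccc1; tert-butyl hydroperoxide CC(C)(C)OO
Why: Proposed new method: the one-flask merger is untested but each event is standard — the phenol adds to the ketene unit of Ph3P=C=C=O to give ester ylide 10, which closes the pyranone ring by intramolecular Wittig reaction with the ortho aldehyde (Bestmann coumarin annulation, closest known type), and the Sharpless kinetic-resolution epoxidation (closest known type for the second stage; phosphine oxide groups are tolerated by the titanium–tartrate catalyst) then transfers oxygen only to the fast-reacting (5S) enantiomer of 11 on the alkene face dictated by L-(+)-tartrate, giving the erythro epoxy alcohol with C5 S (by enantiomer selection) and C6 S (by face selection), while the (5R) enantiomer of 11 is left and removed by chromatography.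

**Compound list**

1 | 3-methylbut-2-enal (prenal) | CC(C)=CC=O | starting material
2 | 3-bromoprop-1-yne (propargyl bromide) | C#CCBr | starting material
3 | bromo(propa-1,2-dien-1-yl)zinc (allenylzinc bromide) | C=C=C[Zn]Br | intermediate
4 | rac-6-methylhept-5-en-1-yn-4-ol | C#CCC(O)C=C(C)C | intermediate
5 | [(1E)-4-(dimethylalumanyloxy)-2,6-dimethylhepta-1,5-dien-1-yl]dimethylalumane (racemic) | C[Al](C)/C=C(\C)CC(O[Al](C)C)C=C(C)C | intermediate
6 | lithium butyl[(1E)-4-(dimethylalumanyloxy)-2,6-dimethylhepta-1,5-dien-1-yl]dimethylalumanuide (racemic) | [Li+].CCCC[Al-](C)(C)/C=C(\C)CC(O[Al](C)C)C=C(C)C | intermediate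
7 | rac-(2E)-3,7-dimethylocta-2,6-diene-1,5-diol | OC/C=C(\C)CC(O)C=C(C)C | intermediate
8 | 2,4-dihydroxy-3-methoxybenzaldehyde | COc1c(O)ccc(C=O)c1O | starting material
9 | rac-2-hydroxy-4-{[(2E)-5-hydroxy-3,7-dimethylocta-2,6-dien-1-yl]oxy}-3-methoxybenzaldehyde | COc1c(OC/C=C(\C)CC(O)C=C(C)C)ccc(C=O)c1O | intermediate
10 | rac-6-formyl-3-{[(2E)-5-hydroxy-3,7-dimethylocta-2,6-dien-1-yl]oxy}-2-methoxyphenyl (triphenylphosphoranylidene)acetate | COc1c(OC/C=C(\C)CC(O)C=C(C)C)ccc(C=O)c1OC(=O)C=P(c1ccccc1)(c1ccccc1)c1ccccc1 | intermediate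
11 | rac-7-{[(2E)-5-hydroxy-3,7-dimethylocta-2,6-dien-1-yl]oxy}-8-methoxy-2H-chromen-2-one | COc1c(OC/C=C(\C)CC(O)C=C(C)C)ccc2ccc(=O)oc12 | intermediate
12 | 7-{[(2E,5S)-5-[(2S)-3,3-dimethyloxiran-2-yl]-5-hydroxy-3-methylpent-2-en-1-yl]oxy}-8-methoxy-2H-chromen-2-one | COc1c(OC/C=C(\C)C[C@H](O)[C@@H]2OC2(C)C)ccc2ccc(=O)oc12 | target

**Totals**

Total step count: 4. Longest linear sequence: 4 steps (1 → 4 → 7 → 9 → 12).

**Steps most likely to fail**

Step 4. Ph3P=O left from the first stage may disturb the titanium–tartrate catalyst. A secondary allylic alcohol with a methyl group cis to the carbinol on the distal alkene carbon is also a slow and only moderately selective substrate for kinetic resolution, so ee and erythro ratio may fall short, and the yield is capped at 50 %. The fallback sets out from 9 and comes back at 12. Run the annulation alone (Ph3P=C=C=O, PhMe, 80 °C) and isolate racemic 11. Oxidise its allylic alcohol with MnO2 (CH2Cl2, rt) to the dienone 7-{[(2E)-3,7-dimethyl-5-oxoocta-2,6-dien-1-yl]oxy}-8-methoxy-2H-chromen-2-one F1. Reduce F1 with catecholborane and the (R)-configured Corey–Bakshi–Shibata catalyst (R)-1-methyl-3,3-diphenyltetrahydro-1H,3H-pyrrolo[1,2-c][1,3,2]oxazaborole (PhMe, −78 °C, alkenyl as the large group) to 7-{[(2E,5S)-5-hydroxy-3,7-dimethylocta-2,6-dien-1-yl]oxy}-8-methoxy-2H-chromen-2-one F2. Epoxidise F2 to near-full conversion with Ti(OiPr)4 (1.0 equiv), diisopropyl L-(+)-tartrate (1.2 equiv) and t-BuOOH (CH2Cl2, −20 °C); this is the matched pair, and the residual (5R) enantiomer reacts slowly and stays behind, giving 12.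

Step 2. The dimethylaluminium alkoxide of a prenyl-type allylic alcohol may ionise or eliminate under the Lewis-acidic Me3Al/Cp2ZrCl2 conditions, and hydroxymethylation of the alanate can be low-yielding. The fallback sets out from 4 and comes back at 7. C-Hydroxymethylate the alkyne (EtMgBr 2.2 equiv, THF, then (CH2O)n) to rac-7-methyloct-6-en-2-yne-1,5-diol F3. Hydroxyl-directed trans-hydroalumination with NaAlH2(OCH2CH2OMe)2 (THF, 0 °C; both alkoxides deliver aluminium to C3) followed by I2 at −78 °C gives rac-(2Z)-3-iodo-7-methylocta-2,6-diene-1,5-diol F4. Me2CuLi (Et2O, 0 °C) replaces iodine by methyl with retention of alkene geometry to give 7.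

Step 3. SN2′ attack, activation of the secondary allylic hydroxyl, or reaction at the 2-OH would erode the Mitsunobu coupling. The fallback sets out from 7 and comes back at 9. Convert only the primary allylic hydroxyl into the chloride with N-chlorosuccinimide/Me2S (CH2Cl2, −30 to 0 °C) to give rac-(6E)-8-chloro-2,6-dimethylocta-2,6-dien-4-ol F5. Then alkylate 8 at its more acidic 4-OH with F5 under weak base (KHCO3, catalytic KI, DMF, 40 °C; the chelated 2-OH stays free) to give 9.

**Further compounds**

F1 | step 4 | 7-{[(2E)-3,7-dimethyl-5-oxoocta-2,6-dien-1-yl]oxy}-8-methoxy-2H-chromen-2-one | COc1c(OC/C=C(\C)CC(=O)C=C(C)C)ccc2ccc(=O)oc12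
F2 | step 4 | 7-{[(2E,5S)-5-hydroxy-3,7-dimethylocta-2,6-dien-1-yl]oxy}-8-methoxy-2H-chromen-2-one | COc1c(OC/C=C(\C)C[C@H](O)C=C(C)C)ccc2ccc(=O)oc12
F3 | step 2 | rac-7-methyloct-6-en-2-yne-1,5-diol | OCC#CCC(O)C=C(C)C
F4 | step 2 | rac-(2Z)-3-iodo-7-methylocta-2,6-diene-1,5-diol | OC/C=C(\I)CC(O)C=C(C)C
F5 | step 3 | rac-(6E)-8-chloro-2,6-dimethylocta-2,6-dien-4-ol | ClC/C=C(\C)CC(O)C=C(C)C
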